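## Retrosynthetic overview

1. The target comes from the 1(10),4-diene ester 22 by a late, substrate-controlled epoxidation of C1=C10; the C8 ester is attached just before, using the (2S,3R)-epoxy acid 21 (Sharpless epoxidation of tiglyl alcohol, then oxidation).
2. The ten-membered ring and the α-methylene lactone come from one radical step: the C8 ketyl of aldehyde 17 (SmI2) adds to C7 of a 3-(acetoxymethyl)butenolide and acetate is then lost. This forms C7–C8, sets C7 and C8, and unveils C11=C13.
3. The butenolide is the first ring formed: ring-closing metathesis of a 2-(acetoxymethyl)acrylate of the C6 bis-allylic alcohol, C6 being set by an asymmetric Nozaki–Hiyama–Kishi coupling of a Z-vinyl iodide with acrolein.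
4. C3 and the E-C1=C10 alkene come from an asymmetric vinylogous Mukaiyama aldol of (Z)-3-iodo-2-methylpropenal (Z-alkene from Duboudin carbomagnesiation of propargyl alcohol) with the dienol ether of tiglic aldehyde; C8 is added by boron-Wittig homologation.
5. Ring order: butenolide (metathesis), then carbocycle (radical closure), then oxirane.

Atom labels C1–C15 are germacranolide numbering of the target (lactone C6–O–C12, C11=C13, C4=C5, oxirane C1–C10, C14 on C10, C15 on C4). Bpin = 4,4,5,5-tetramethyl-1,3,2-dioxaborolan-2-yl.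

Assumption: the SMILES is taken literally, so the C8 ester is (2S,3R)-2,3-dimethyloxirane-2-carboxylate (tiglic series, cis methyls); the absolute sense of the catalyst-controlled step 4 is assigned by the usual models, would be checked by Mosher analysis, and the antipodal catalyst is used if it proves opposite. Step 7 is written for the ligand enantiomer that delivers the drawn C6 configuration, which would also be checked by Mosher analysis.

## Route

Step 1
Reactants: 1 prop-2-yn-1-ol
Product: 3 (Z)-3-iodo-2-methylprop-2-en-1-ol, via alkenylmagnesium alkoxide 2 (not isolated)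
Conditions: MeMgBr (2.5 equiv), CuI (10 mol %), THF, −10 °C to rt; then I2, −78 to 0 °C; 1 M HCl
Reagents that add atoms: methylmagnesium bromide, C[Mg]Br; iodine, II
Why: Copper-catalysed anti-carbomagnesiation of the propargylic alkoxide (Duboudin reaction) puts methyl on the internal carbon and magnesium on the terminal carbon cis to the CH2O group in a five-membered chelate, so iodinolysis with retention gives the Z-iodide that fixes the later C4=C5 geometry.

Step 2
Reactants: 3 (Z)-3-iodo-2-methylprop-2-en-1-ol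
Product: 4 (Z)-3-iodo-2-methylprop-2-enal
Conditions: activated MnO2 (15 equiv), CH2Cl2, rt, dark; used at once
Reagents that add atoms: none
Why: Allylic oxidation with MnO2 is neutral and heterogeneous, so the primary allylic alcohol becomes the enal without touching the vinyl iodide or isomerising the Z double bond.

Step 3
Reactants: 5 (E)-2-methylbut-2-enal
Product: 6 (E)-tert-butyl(dimethyl)[(2-methylbuta-1,3-dien-1-yl)oxy]silane
Conditions: TBSOTf (1.1 equiv), Et3N (1.5 equiv), Et2O, 0 °C to rt
Reagents that add atoms: tert-butyldimethylsilyl trifluoromethanesulfonate, CC(C)(C)[Si](C)(C)OS(=O)(=O)C(F)(F)F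
Why: Soft enolisation (O-silylation, then loss of a γ-proton from the terminal methyl group) gives the 1-silyloxydiene that serves as the vinylogous nucleophile; its enol ether geometry is irrelevant because it is lost in the next step.

Step 4
Reactants: 4 (Z)-3-iodo-2-methylprop-2-enal; 6 (E)-tert-butyl(dimethyl)[(2-methylbuta-1,3-dien-1-yl)oxy]silane
Product: 7 (2E,5S,6Z)-5-hydroxy-7-iodo-2,6-dimethylhepta-2,6-dienal
Conditions: (R)-4-(1H-indol-3-ylmethyl)-3-(4-methylbenzenesulfonyl)-2-phenyl-1,3,2-oxazaborolidin-5-one (50 mol %), i-PrOH (1.2 equiv), EtCN, −78 °C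
Reagents that add atoms: none
Why: Oxazaborolidinone-promoted asymmetric vinylogous Mukaiyama aldol reaction, in which the diene terminus attacks the Si face of the boron-bound aldehyde to set C3 (S) under catalyst control and gives the E-enal (C1=C10) from the s-trans diene, with i-PrOH taking up the silyl group.

Step 5
Reactants: 7 (2E,5S,6Z)-5-hydroxy-7-iodo-2,6-dimethylhepta-2,6-dienal
Product: 8 (1Z,3S,5E,7E)-1-iodo-2,6-dimethyl-8-Bpin-octa-1,5,7-trien-3-ol
Conditions: CH2(Bpin)2 (2.3 equiv), LiTMP (2.2 equiv), THF, 0 °C (pre-formed); then 7, −78 °C to rt; aq. NH4Cl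
Reagents that add atoms: bis(4,4,5,5-tetramethyl-1,3,2-dioxaborolan-2-yl)methane, CC1(C)OB(CB2OC(C)(C)C(C)(C)O2)OC1(C)C
Why: Boron-Wittig olefination (1,2-addition of the α-boryl carbanion to the aldehyde, then syn-elimination of borate) adds C8 as an alkenylboronate, a latent aldehyde that already has C9 in place, while the second equivalent of carbanion only deprotonates the hydroxyl and C3 is untouched.

Step 6
Reactants: 8 (1Z,3S,5E,7E)-1-iodo-2,6-dimethyl-8-Bpin-octa-1,5,7-trien-3-ol; 9 3-methylbutanoyl chloride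
Product: 10 (1Z,3S,5E,7E)-1-iodo-2,6-dimethyl-8-Bpin-octa-1,5,7-trien-3-yl 3-methylbutanoate
Conditions: pyridine (3 equiv), DMAP (5 mol %), CH2Cl2, 0 °C
Reagents that add atoms: none
Why: DMAP-catalysed acylation of the secondary allylic alcohol with retention installs the C3 isovalerate of the target early, so it also serves as the only protection C3 needs.

Step 7
Reactants: 10 (1Z,3S,5E,7E)-1-iodo-2,6-dimethyl-8-Bpin-octa-1,5,7-trien-3-yl 3-methylbutanoate; 11 prop-2-enal
Product: 12 (3S,4Z,6S,8E,10E)-3-hydroxy-5,9-dimethyl-11-Bpin-undeca-1,4,8,10-tetraen-6-yl 3-methylbutanoate (carbinol = C6; S here by CIP, same spatial arrangement as 6R in the lactone)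
Conditions: CrCl2 (4 equiv), NiCl2 (2 mol %), N-[2-(4-isopropyl-4,5-dihydro-1,3-oxazol-2-yl)-6-methylphenyl]methanesulfonamide (4.4 equiv, enantiomer chosen for the S carbinol), Et3N (4.4 equiv), 11 (3 equiv), THF, rt
Reagents that add atoms: none
Why: Asymmetric Nozaki–Hiyama–Kishi coupling, in which zerovalent nickel inserts into the vinyl iodide and the vinylchromium formed with retention of the Z geometry adds 1,2 to acrolein inside the chiral sulfonamide–chromium complex, setting C6 under reagent control while ester and boronate are inert.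

Step 8
Reactants: 12 (3S,4Z,6S,8E,10E)-3-hydroxy-5,9-dimethyl-11-Bpin-undeca-1,4,8,10-tetraen-6-yl 3-methylbutanoate; 13 2-(bromomethyl)prop-2-enoic acid
Product: 15 (3S,4Z,6S,8E,10E)-3-{[2-(acetoxymethyl)prop-2-enoyl]oxy}-5,9-dimethyl-11-Bpin-undeca-1,4,8,10-tetraen-6-yl 3-methylbutanoate, via bromomethylacrylate ester 14 (not isolated)
Conditions: 13 (1.5 equiv), DCC (1.6 equiv), DMAP (5 mol %), CH2Cl2, −20 to 0 °C; filter; then KOAc (3 equiv), 18-crown-6 (10 mol %), MeCN, rt
Reagents that add atoms: potassium acetate, CC(=O)[O-].[K+]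
Why: Steglich esterification acylates the bis-allylic alcohol with retention at C6 and no ionisation, and SN2 displacement of the activated allylic bromide by acetate then gives a C13 leaving group that SmI2 does not reduce directly.

Step 9
Reactants: 15 (3S,4Z,6S,8E,10E)-3-{[2-(acetoxymethyl)prop-2-enoyl]oxy}-5,9-dimethyl-11-Bpin-undeca-1,4,8,10-tetraen-6-yl 3-methylbutanoate
Product: 16 [(5R)-5-{(1Z,3S,5E,7E)-2,6-dimethyl-3-[(3-methylbutanoyl)oxy]-8-Bpin-octa-1,5,7-trien-1-yl}-2-oxo-2,5-dihydrofuran-3-yl]methyl acetate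
Conditions: second-generation Hoveyda–Grubbs catalyst (10 mol %), toluene (2 mM), 60 °C, argon sparge
Reagents that add atoms: none
Why: Ring-closing metathesis, in which the ruthenium carbene forms at the terminal vinyl group and closes onto the 1,1-disubstituted acrylate to give the five-membered butenolide with loss of ethene, the trisubstituted alkenes and the conjugated alkenylboronate being far slower and C6 untouched.

Step 10
Reactants: 16 [(5R)-5-{(1Z,3S,5E,7E)-2,6-dimethyl-3-[(3-methylbutanoyl)oxy]-8-Bpin-octa-1,5,7-trien-1-yl}-2-oxo-2,5-dihydrofuran-3-yl]methyl acetate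
Product: 17 [(5R)-5-{(1Z,3S,5E)-2,6-dimethyl-3-[(3-methylbutanoyl)oxy]-8-oxoocta-1,5-dien-1-yl}-2-oxo-2,5-dihydrofuran-3-yl]methyl acetate
Conditions: 30% H2O2 (3 equiv), pH 7 phosphate buffer, THF, 0 °C; used crude at once
Reagents that add atoms: hydrogen peroxide, OO
Why: Oxidation of the alkenylboronate (1,2-shift from boron to oxygen) gives the dienol, which ketonises by kinetic protonation at the α-carbon C9 (the same selectivity that underlies photodeconjugation) to the β,γ-unsaturated C8 aldehyde, the cold near-neutral medium sparing the butenolide and preventing conjugation.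

Step 11
Reactants: 17 [(5R)-5-{(1Z,3S,5E)-2,6-dimethyl-3-[(3-methylbutanoyl)oxy]-8-oxoocta-1,5-dien-1-yl}-2-oxo-2,5-dihydrofuran-3-yl]methyl acetate
Product: 18 (3aR,4R,6E,9S,10Z,11aR)-4-hydroxy-6,10-dimethyl-3-methylidene-2-oxo-2,3,3a,4,5,8,9,11a-octahydrocyclodeca[b]furan-9-yl 3-methylbutanoate
Conditions: SmI2 (2.5 equiv, 0.1 M in THF), 17 added by syringe pump over 4 h (final 2 mM), THF, −78 to −20 °C, no HMPA, no proton source; then sat. NH4Cl
Reagents that add atoms: none
Why: Proposed new method: single-electron reduction of the aldehyde gives the C8 ketyl radical, which adds to the β-carbon C7 of the butenolide in a ten-membered ring closure pre-organised by the E and Z alkenes, a second electron turns the α-radical into a trivalent samarium enolate that expels acetate (E1cB) to give C11=C13; attack anti to the C5 chain on C6 gives the trans-lactone (7R), and the non-chelated anti ketyl–olefin transition state (O–Sm anti to C11, ring bonds C6–C7–C8–C9 extended) gives 8R; the closest known reactions are SmI2 ketyl–olefin additions to unsaturated esters and lactones including medium-ring cases, β-elimination of β-acetoxy samarium enolates, and metal-mediated couplings of aldehydes with 3-(halomethyl)butenolides that give β-(hydroxyalkyl)-α-methylene-γ-butyrolactones.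

Step 12
Reactants: 19 (E)-2-methylbut-2-en-1-ol
Product: 20 [(2R,3R)-2,3-dimethyloxiran-2-yl]methanol
Conditions: Ti(OiPr)4 (5 mol %), D-(−)-diisopropyl tartrate (6 mol %), t-BuOOH (2 equiv), 4 Å sieves, CH2Cl2, −20 °C
Reagents that add atoms: tert-butyl hydroperoxide, CC(C)(C)OO
Why: Sharpless asymmetric epoxidation, where the D-(−)-tartrate complex delivers oxygen to the face of the E-allylic alcohol that gives the (2R,3R)-epoxide (the antipode of the 2S,3S product obtained with L-(+)-tartrate) and the E geometry is retained as cis methyls.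

Step 13
Reactants: 20 [(2R,3R)-2,3-dimethyloxiran-2-yl]methanol
Product: 21 (2S,3R)-2,3-dimethyloxirane-2-carboxylic acid
Conditions: RuCl3 hydrate (2 mol %), NaIO4 (4 equiv), CCl4/MeCN/H2O, rt
Reagents that add atoms: sodium periodate, [Na+].[O-]I(=O)(=O)=O; water, O
Why: Catalytic RuO4 oxidation of the primary alcohol to the acid leaves the oxirane intact, and the descriptor at C2 changes from R to S only because CO2H outranks the ring carbon.

Step 14
Reactants: 18 (3aR,4R,6E,9S,10Z,11aR)-4-hydroxy-6,10-dimethyl-3-methylidene-2-oxo-2,3,3a,4,5,8,9,11a-octahydrocyclodeca[b]furan-9-yl 3-methylbutanoate; 21 (2S,3R)-2,3-dimethyloxirane-2-carboxylic acid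
Product: 22 (3aR,4R,6E,9S,10Z,11aR)-6,10-dimethyl-3-methylidene-9-[(3-methylbutanoyl)oxy]-2-oxo-2,3,3a,4,5,8,9,11a-octahydrocyclodeca[b]furan-4-yl (2S,3R)-2,3-dimethyloxirane-2-carboxylate
Conditions: 21 (2 equiv), DCC (2.2 equiv), DMAP (0.5 equiv), CH2Cl2, 0 °C to rt
Reagents that add atoms: none
Why: Steglich esterification acylates the C8 hydroxyl with retention, and the quaternary α-carbon of the epoxy acid cannot epimerise.

Step 15
Reactants: 22 (3aR,4R,6E,9S,10Z,11aR)-6,10-dimethyl-3-methylidene-9-[(3-methylbutanoyl)oxy]-2-oxo-2,3,3a,4,5,8,9,11a-octahydrocyclodeca[b]furan-4-yl (2S,3R)-2,3-dimethyloxirane-2-carboxylate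
Product: 23 CNP0167461.3, (1R,3S,4Z,6R,7R,8R,10R)-1,10-epoxy-3-(3-methylbutanoyloxy)-8-[(2S,3R)-2,3-dimethyloxirane-2-carbonyloxy]germacra-4,11(13)-dien-12,6-olide
Conditions: mCPBA (1.1 equiv), NaHCO3, CH2Cl2, 0 °C
Reagents that add atoms: 3-chloroperoxybenzoic acid, OOC(=O)c1cccc(Cl)c1
Why: Prilezhaev epoxidation is chemoselective for C1=C10, the only electron-rich alkene (C4=C5 carries two allylic acyloxy groups, C11=C13 is conjugated), and attack on the exposed outer face of the preferred ring conformer with C14 on the β-face gives the 1β,10α (1R,10R) oxirane, as in peracid epoxidations of related germacranolides, the bicarbonate buffer preventing acid-induced transannular cyclisation.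

## Compound list

1 | prop-2-yn-1-ol | C#CCO | starting material
2 | bromomagnesium (Z)-3-(bromomagnesio)-2-methylprop-2-en-1-olate | Br[Mg]/C=C(/C)CO[Mg]Br | intermediate (not isolated)
3 | (Z)-3-iodo-2-methylprop-2-en-1-ol | OC/C(C)=C\I | intermediate
4 | (Z)-3-iodo-2-methylprop-2-enal | O=C/C(C)=C\I | intermediate
5 | (E)-2-methylbut-2-enal | C/C=C(\C)C=O | starting material
6 | (E)-tert-butyl(dimethyl)[(2-methylbuta-1,3-dien-1-yl)oxy]silane | C=C/C(C)=C/O[Si](C)(C)C(C)(C)C | intermediate
7 | (2E,5S,6Z)-5-hydroxy-7-iodo-2,6-dimethylhepta-2,6-dienal | O=C/C(C)=C/C[C@H](O)/C(C)=C\I | intermediate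
8 | (1Z,3S,5E,7E)-1-iodo-2,6-dimethyl-8-(4,4,5,5-tetramethyl-1,3,2-dioxaborolan-2-yl)octa-1,5,7-trien-3-ol | CC1(C)OB(/C=C/C(C)=C/C[C@H](O)/C(C)=C\I)OC1(C)C | intermediate
9 | 3-methylbutanoyl chloride | CC(C)CC(Cl)=O | starting material
10 | (1Z,3S,5E,7E)-1-iodo-2,6-dimethyl-8-(4,4,5,5-tetramethyl-1,3,2-dioxaborolan-2-yl)octa-1,5,7-trien-3-yl 3-methylbutanoate | CC1(C)OB(/C=C/C(C)=C/C[C@H](OC(=O)CC(C)C)/C(C)=C\I)OC1(C)C | intermediate
11 | prop-2-enal | C=CC=O | starting material
12 | (3S,4Z,6S,8E,10E)-3-hydroxy-5,9-dimethyl-11-(4,4,5,5-tetramethyl-1,3,2-dioxaborolan-2-yl)undeca-1,4,8,10-tetraen-6-yl 3-methylbutanoate | CC1(C)OB(/C=C/C(C)=C/C[C@H](OC(=O)CC(C)C)/C(C)=C\[C@@H](O)C=C)OC1(C)C | intermediate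
13 | 2-(bromomethyl)prop-2-enoic acid | C=C(CBr)C(=O)O | starting material
14 | (3S,4Z,6S,8E,10E)-3-{[2-(bromomethyl)prop-2-enoyl]oxy}-5,9-dimethyl-11-(4,4,5,5-tetramethyl-1,3,2-dioxaborolan-2-yl)undeca-1,4,8,10-tetraen-6-yl 3-methylbutanoate | CC1(C)OB(/C=C/C(C)=C/C[C@H](OC(=O)CC(C)C)/C(C)=C\[C@@H](OC(=O)C(=C)CBr)C=C)OC1(C)C | intermediate (not isolated)
15 | (3S,4Z,6S,8E,10E)-3-{[2-(acetoxymethyl)prop-2-enoyl]oxy}-5,9-dimethyl-11-(4,4,5,5-tetramethyl-1,3,2-dioxaborolan-2-yl)undeca-1,4,8,10-tetraen-6-yl 3-methylbutanoate | CC1(C)OB(/C=C/C(C)=C/C[C@H](OC(=O)CC(C)C)/C(C)=C\[C@@H](OC(=O)C(=C)COC(C)=O)C=C)OC1(C)C | intermediate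
16 | [(5R)-5-{(1Z,3S,5E,7E)-2,6-dimethyl-3-[(3-methylbutanoyl)oxy]-8-(4,4,5,5-tetramethyl-1,3,2-dioxaborolan-2-yl)octa-1,5,7-trien-1-yl}-2-oxo-2,5-dihydrofuran-3-yl]methyl acetate | CC1(C)OB(/C=C/C(C)=C/C[C@H](OC(=O)CC(C)C)/C(C)=C\[C@H]2OC(=O)C(COC(C)=O)=C2)OC1(C)C | intermediate
17 | [(5R)-5-{(1Z,3S,5E)-2,6-dimethyl-3-[(3-methylbutanoyl)oxy]-8-oxoocta-1,5-dien-1-yl}-2-oxo-2,5-dihydrofuran-3-yl]methyl acetate | O=CC/C(C)=C/C[C@H](OC(=O)CC(C)C)/C(C)=C\[C@H]1OC(=O)C(COC(C)=O)=C1 | intermediate
18 | (3aR,4R,6E,9S,10Z,11aR)-4-hydroxy-6,10-dimethyl-3-methylidene-2-oxo-2,3,3a,4,5,8,9,11a-octahydrocyclodeca[b]furan-9-yl 3-methylbutanoate | C=C1C(=O)O[C@@H]2/C=C(/C)[C@@H](OC(=O)CC(C)C)C/C=C(\C)C[C@@H](O)[C@@H]12 | intermediate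
19 | (E)-2-methylbut-2-en-1-ol | C/C=C(\C)CO | starting material
20 | [(2R,3R)-2,3-dimethyloxiran-2-yl]methanol | OC[C@@]1(C)O[C@@H]1C | intermediate
21 | (2S,3R)-2,3-dimethyloxirane-2-carboxylic acid | OC(=O)[C@@]1(C)O[C@@H]1C | intermediate
22 | (3aR,4R,6E,9S,10Z,11aR)-6,10-dimethyl-3-methylidene-9-[(3-methylbutanoyl)oxy]-2-oxo-2,3,3a,4,5,8,9,11a-octahydrocyclodeca[b]furan-4-yl (2S,3R)-2,3-dimethyloxirane-2-carboxylate | C=C1C(=O)O[C@@H]2/C=C(/C)[C@@H](OC(=O)CC(C)C)C/C=C(\C)C[C@@H](OC(=O)[C@@]3(C)O[C@@H]3C)[C@@H]12 | intermediate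
23 | CNP0167461.3, (1R,3S,4Z,6R,7R,8R,10R)-1,10-epoxy-3-(3-methylbutanoyloxy)-8-[(2S,3R)-2,3-dimethyloxirane-2-carbonyloxy]germacra-4,11(13)-dien-12,6-olide | C=C1C(=O)O[C@@H]2/C=C(/C)[C@@H](OC(=O)CC(C)C)C[C@H]3O[C@]3(C)C[C@@H](OC(=O)[C@@]3(C)O[C@@H]3C)[C@@H]12 | target

## Step count and risks

Total step count: 15. Longest linear sequence: 12 steps (1, 2, 4, 5, 6, 7, 8, 9, 10, 11, 14, 15).

The three steps most likely to fail:

**Step 11 (radical macrocyclisation).** Closing a ten-membered ring by ketyl addition is entropically demanding, and the butenolide may be reduced before the aldehyde. The fallback moves the radical to the lactone side. It sets out from 14, which is worked up before the acetate exchange. Ring-closing metathesis under the step 9 conditions gives the bromomethyl butenolide boronate F1, and buffered H2O2 oxidation as in step 10 gives the bromo aldehyde F2. Slow addition of F2 to SmI2 in THF reduces the allylic C–Br bond first. The resulting 2-oxo-2,5-dihydrofuran-3-ylmethyl radical, after a second electron, closes through its γ-carbon C7 onto the aldehyde in a Barbier-type macrocyclisation. This is the mode with direct precedent in ten-membered germacranolide closures, and it returns to the route at 18.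

**Step 15 (face selectivity of the final epoxidation).** The outcome depends on the ring conformation, and the product is acid-sensitive. The fallback sets out from 18 and replaces substrate control by reagent control before the glycidic ester is attached. Shi epoxidation (1,2:4,5-di-O-isopropylidene-β-D-erythro-2,3-hexodiulo-2,6-pyranose, 30 mol %, Oxone, K2CO3 buffer, MeCN/dimethoxymethane, 0 °C; the antipodal ketone if mismatched) gives the epoxy alcohol F4. Esterification of F4 with 21 (DCC, DMAP) arrives directly at 23.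

**Step 7 (asymmetric Nozaki–Hiyama–Kishi coupling).** The remote C3 centre gives no help, so the C6 selectivity rests entirely on the ligand. The fallback sets out from 10 and creates C6 by reduction instead of C–C bond formation. Carbonylative Stille coupling with tributyl(vinyl)stannane (CO 1 atm, Pd2(dba)3, AsPh3, THF, 50 °C) gives the cross-conjugated dienone F3. CBS reduction of F3 with (R)-1-methyl-3,3-diphenyl-tetrahydro-1H,3H-pyrrolo[1,2-c][1,3,2]oxazaborole and catecholborane at −78 °C (trisubstituted alkenyl as the large group, vinyl as the small one) returns to the route at 12.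

## Further compounds

F1 | step 11 | (1Z,3S,5E,7E)-1-[(2R)-4-(bromomethyl)-5-oxo-2,5-dihydrofuran-2-yl]-2,6-dimethyl-8-(4,4,5,5-tetramethyl-1,3,2-dioxaborolan-2-yl)octa-1,5,7-trien-3-yl 3-methylbutanoate | CC1(C)OB(/C=C/C(C)=C/C[C@H](OC(=O)CC(C)C)/C(C)=C\[C@H]2OC(=O)C(CBr)=C2)OC1(C)C
F2 | step 11 | (1Z,3S,5E)-1-[(2R)-4-(bromomethyl)-5-oxo-2,5-dihydrofuran-2-yl]-2,6-dimethyl-8-oxoocta-1,5-dien-3-yl 3-methylbutanoate | O=CC/C(C)=C/C[C@H](OC(=O)CC(C)C)/C(C)=C\[C@H]1OC(=O)C(CBr)=C1
F3 | step 7 | (4Z,6S,8E,10E)-5,9-dimethyl-3-oxo-11-(4,4,5,5-tetramethyl-1,3,2-dioxaborolan-2-yl)undeca-1,4,8,10-tetraen-6-yl 3-methylbutanoate | CC1(C)OB(/C=C/C(C)=C/C[C@H](OC(=O)CC(C)C)/C(C)=C\C(=O)C=C)OC1(C)C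
F4 | step 15 | (1R,3S,4Z,6R,7R,8R,10R)-1,10-epoxy-8-hydroxy-3-(3-methylbutanoyloxy)germacra-4,11(13)-dien-12,6-olide | C=C1C(=O)O[C@@H]2/C=C(/C)[C@@H](OC(=O)CC(C)C)C[C@H]3O[C@]3(C)C[C@@H](O)[C@@H]12
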